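**Strategy.** The target, 3,4,6-tribromo-2-(5-bromo-2-hydroxyphenoxy)phenol, is achiral. Ring B (the tribromo ring, phenol numbering) carries the contiguous triad C1–OH, C2–OAr, C3–Br, which is the retron of a 2-oxy-1,3-dione. The ether C2–O bond is therefore made while ring B is still alicyclic: Rh-carbenoid O–H insertion of 2-diazocyclohexane-1,3-dione into 5-bromo-2-methoxyphenol (ring A). One carbonyl later becomes the C3–Br that no aromatic bromination could place (ortho to OAr, meta to OH), the other becomes the C1–OH, and a brominative aromatization adds Br at C4 and C6. The key step unites both halves at a symmetric carbene carbon without any aryl electrophile.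

Key step: step 2

Remark: the target has no stereocenter and no configurationally stable axis, so it is a single achiral compound and no stereocontrol is required; intermediate 6 is racemic and its stereocenter is destroyed on aromatization.

**Step 1**
Reactants: 1 cyclohexane-1,3-dione
Product: 2 2-diazocyclohexane-1,3-dione
Conditions: p-ABSA (1.05 equiv), Et3N (1.1 equiv), MeCN, 0 °C → rt
Reagents that add atoms: 4-acetamidobenzenesulfonyl azide (p-ABSA), CC(=O)Nc1ccc(cc1)S(=O)(=O)N=[N+]=[N-]
Why: Regitz diazo transfer to the doubly activated C2 methylene of a cyclic 1,3-dione is a standard, clean reaction, and the sulfonamide by-product is removed by filtration and basic wash.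

**Step 2**
Reactants: 2 2-diazocyclohexane-1,3-dione; 3 5-bromo-2-methoxyphenol
Product: 4 2-(5-bromo-2-methoxyphenoxy)-3-hydroxycyclohex-2-en-1-one (enol form of the 2-aryloxy-1,3-dione)
Conditions: Rh2(OAc)4 (1 mol %), 3 (1.5 equiv), slow addition of 2, PhCF3, 80 °C
Reagents that add atoms: none
Why: Rh2(OAc)4 extrudes N2 from 2 to give an electrophilic acceptor/acceptor rhodium carbenoid, the phenol oxygen of 3 adds to the carbene carbon to form an oxonium ylide, and a 1,2-proton shift releases the catalyst and the 2-aryloxy-1,3-dione, which rests as enol 4. The closest known reaction type is the Rh(II)-catalysed O–H insertion of α-diazo-1,3-dicarbonyl compounds into phenols. No ring is closed and no stereocenter is formed; the new bond is the inter-ring ether C–O bond, made at a carbon flanked only by two planar carbonyls, so the ortho,ortho′-congestion that an aryl electrophile would carry at C2 of ring B (between C1–O and C3–Br) is absent. The step needs chemoselectivity for O–H insertion over aromatic C–H insertion or cyclopropanation, Wolff rearrangement and a second insertion into the acidic enol of 4; the bromine-deactivated ring of 3, the fast proton transfer open to an O–H ylide, the excess of 3 and the slow addition of 2 should secure it. No regiochemical question arises because 2 is symmetric and 3 has a single OH, and the aryl C–Br bond is inert to Rh(II) carboxylates.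

**Step 3**
Reactants: 4 2-(5-bromo-2-methoxyphenoxy)-3-hydroxycyclohex-2-en-1-one
Product: 5 3-bromo-2-(5-bromo-2-methoxyphenoxy)cyclohex-2-en-1-one
Conditions: Ph3PBr2 (1.15 equiv), Et3N (1.2 equiv), CH2Cl2, 0 °C → rt
Reagents that add atoms: dibromotriphenylphosphorane (Ph3PBr2), BrP(Br)(c1ccccc1)(c1ccccc1)c1ccccc1
Why: This is the established conversion of a cyclic 1,3-dione into its β-bromo enone (O-phosphonium activation of the vinylogous acid, then addition–elimination by bromide), and because the dione is symmetric only one product can form, with Br on the carbon that becomes C3 of ring B.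

**Step 4**
Reactants: 5 3-bromo-2-(5-bromo-2-methoxyphenoxy)cyclohex-2-en-1-one
Product: 9 3,4,6-tribromo-2-(5-bromo-2-methoxyphenoxy)phenol, via α′-bromo enone 6 (not isolated), via monobromophenol 7 (not isolated), via dibromophenol 8 (not isolated)
Conditions: Br2 (3.05 equiv), anhydrous AcOH/CH2Cl2 (1:1), dark, 0 °C → 40 °C
Reagents that add atoms: bromine, BrBr
Why: This is a bromination–dehydrobromination aromatization of a cyclohexenone (acid-catalysed enol bromination, loss of HBr through the dienol, tautomerization to phenol 7) followed by ordinary para then ortho electrophilic bromination of the phenol; the only ring-B carbons that enolization or the OH group can activate (C4 and C6) are exactly those that carry Br in the target, while C5 and the bromine-deactivated anisole ring A should stay untouched at this stoichiometry.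

**Step 5**
Reactants: 9 3,4,6-tribromo-2-(5-bromo-2-methoxyphenoxy)phenol
Product: 11 3,4,6-tribromo-2-(5-bromo-2-hydroxyphenoxy)phenol (CNP0307618.0), via bis-O-dibromoboryl derivative 10 (not isolated)
Conditions: BBr3 (3.0 equiv), CH2Cl2, −78 °C → rt; then ice/H2O, acidic work-up without base
Reagents that add atoms: none
Why: BBr3 demethylation of an aryl methyl ether (Lewis acid activation, SN2 attack of bromide on the methyl group) leaves the diaryl ether and the aryl C–Br bonds intact, and the acidic work-up avoids a base-induced Smiles migration in the ortho-hydroxy diaryl ether.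

**Compound list**
1 | cyclohexane-1,3-dione | O=C1CCCC(=O)C1 | starting material
2 | 2-diazocyclohexane-1,3-dione | [N-]=[N+]=C1C(=O)CCCC1=O | intermediate
3 | 5-bromo-2-methoxyphenol | COc1ccc(Br)cc1O | starting material
4 | 2-(5-bromo-2-methoxyphenoxy)-3-hydroxycyclohex-2-en-1-one | COc1ccc(Br)cc1OC1=C(O)CCCC1=O | intermediate
5 | 3-bromo-2-(5-bromo-2-methoxyphenoxy)cyclohex-2-en-1-one | COc1ccc(Br)cc1OC1=C(Br)CCCC1=O | intermediate
6 | 3,6-dibromo-2-(5-bromo-2-methoxyphenoxy)cyclohex-2-en-1-one (α′-bromo enone, racemic) | COc1ccc(Br)cc1OC1=C(Br)CCC(Br)C1=O | intermediate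
7 | 3-bromo-2-(5-bromo-2-methoxyphenoxy)phenol | COc1ccc(Br)cc1Oc1c(O)cccc1Br | intermediate
8 | 3,4-dibromo-2-(5-bromo-2-methoxyphenoxy)phenol | COc1ccc(Br)cc1Oc1c(O)ccc(Br)c1Br | intermediate
9 | 3,4,6-tribromo-2-(5-bromo-2-methoxyphenoxy)phenol | COc1ccc(Br)cc1Oc1c(O)c(Br)cc(Br)c1Br | intermediate
10 | bis-O-dibromoboryl derivative of the target | BrB(Br)Oc1ccc(Br)cc1Oc1c(OB(Br)Br)c(Br)cc(Br)c1Br | intermediate
11 | 3,4,6-tribromo-2-(5-bromo-2-hydroxyphenoxy)phenol | Oc1ccc(Br)cc1Oc1c(O)c(Br)cc(Br)c1Br | target

**Total step count:** 5. **Longest linear sequence:** 5 (1 → 2 → 4 → 5 → 9 → 11).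

**Steps most likely to fail**

Step 2. The rhodium carbenoid may be diverted into aromatic C–H insertion or cyclopropanation of the phenol ring, into Wolff rearrangement, or into a second insertion into the acidic enol of the product, so that O–H insertion is eroded. The fallback sets out from 3 and comes back at 4; it keeps the alicyclic ring-B idea but closes the dione ring after the ether bond is made. Commercial methyl 5-oxohexanoate is brominated at its methyl terminus (Br2, MeOH, 0 °C) to methyl 6-bromo-5-oxohexanoate F1. Phenol 3 is O-alkylated with F1 (K2CO3, acetone, reflux) to methyl 6-(5-bromo-2-methoxyphenoxy)-5-oxohexanoate F2. An intramolecular Claisen condensation of F2 (t-BuOK, THF, 0 °C → rt, then aqueous HCl), in which the aryloxy-substituted ketone α-carbon attacks the ester, closes the six-membered 1,3-dione 4.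

Step 4. Electrophilic bromination of ring A may compete, or dehydrobromination may stay incomplete, which would give mixtures that differ in bromine count. The fallback sets out from 3 and comes back at 7; it abandons the alicyclic ring B for this stage. SNAr of 3 on commercial 3-bromo-2-fluorobenzaldehyde (K2CO3, DMF, 90 °C) should give 3-bromo-2-(5-bromo-2-methoxyphenoxy)benzaldehyde F3. Baeyer–Villiger (Dakin-type) oxidation with mCPBA (CH2Cl2, rt) should give 3-bromo-2-(5-bromo-2-methoxyphenoxy)phenyl formate F4, and methanolysis (K2CO3, MeOH, 0 °C) then gives 7. Phenol 7 is dibrominated in a separate, stoichiometry-controlled operation (Br2, 2.0 equiv, AcOH/CH2Cl2, 0 °C) to 9.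

Step 3. Activation of the enol may be incomplete, or the vinylogous acyl bromide may revert by hydrolysis during work-up. The fallback sets out from 3 and comes back at 5. The phenoxide of 3 opens commercial 2,3-epoxycyclohexanone (7-oxabicyclo[4.1.0]heptan-2-one) at the α-carbon and the resulting β-hydroxy ketone dehydrates in the same pot (Cs2CO3, DMF, 70 °C) to 2-(5-bromo-2-methoxyphenoxy)cyclohex-2-en-1-one F5. Bromine (1.0 equiv, CH2Cl2, −78 °C) adds to the enol-ether double bond at C3 and Et3N eliminates HBr to give 5.

**Further compounds**
F1 | step 2 | methyl 6-bromo-5-oxohexanoate | COC(=O)CCCC(=O)CBr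
F2 | step 2 | methyl 6-(5-bromo-2-methoxyphenoxy)-5-oxohexanoate | COC(=O)CCCC(=O)COc1cc(Br)ccc1OC
F3 | step 4 | 3-bromo-2-(5-bromo-2-methoxyphenoxy)benzaldehyde | COc1ccc(Br)cc1Oc1c(C=O)cccc1Br
F4 | step 4 | 3-bromo-2-(5-bromo-2-methoxyphenoxy)phenyl formate | COc1ccc(Br)cc1Oc1c(OC=O)cccc1Br
F5 | step 3 | 2-(5-bromo-2-methoxyphenoxy)cyclohex-2-en-1-one | COc1ccc(Br)cc1OC1=CCCCC1=O
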